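**Plan**

1. Retrosynthesis cuts the polyene at C10=C11 and C10'=C11' (two Horner–Wadsworth–Emmons olefinations) into a ring A C14 aldehyde, a ring B C14 aldehyde and a C2-symmetric C12 bis-phosphonate; the last is cut at the central C15–C15' bond (Stille coupling of a C6 alkenylstannane with the alkenyl iodide made from the same stannane).
2. Ring B is ring A plus water across C4=C5 (C5' tertiary OH, C4' H2), so both aldehydes trace back to one cyclohexadienyl ester. Ring A is cut at C4=C5 (ring-closing metathesis) to an acyclic triene ester, and this at C5–C6 (carbocupration of an ynoate).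
3. Enabling feature: C4=C5 is the only endocyclic olefin of ring A, a trisubstituted bond between the C3 carbinol carbon and the C6 ylidene carbon, with the C1 gem-dimethyl group in the tether; the exocyclic C6=C7 bond is an electron-poor enoate and stays out of the metathesis.
4. Forward: chiral chain from isobutyronitrile and (S)-epichlorohydrin, ynoate, syn-carbocupration (sets 6E before the ring exists), metathesis to ring A. Then divergence: chain extension to the ring A aldehyde, or epoxidation, inversion, hydride opening and chain extension to the ring B aldehyde. Linker, two olefinations and desilylation follow.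
5. Stereocenters: C3 (S) is bought with epichlorohydrin; C5' (S) is relayed from it by hydroxyl-directed epoxidation of the metathesis olefin; C3' (R) comes from Mitsunobu inversion of the same carbinol; hydride opening at C4' then gives the trans-3',5'-diol.
6. Olefin geometry: 6E/6'E from the syn-carbocupration, 8E/8'E from a stabilised Wittig ylide, 12E/14E (and primed) from the commercial (E)-enynol and syn-hydrostannation, carried with retention through iododestannylation and Stille coupling, 10E/10'E from the phosphonate olefinations.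

Key step: step 8

Remark: locants such as C3, C4, C5, C6 (primed for ring B) follow the carotenoid numbering of the target; (S)-epichlorohydrin is assumed to react with the lithiated nitrile at its epoxide CH2 and not at C–Cl.

**Route**

Step 1
Reactants: 1 isobutyronitrile; 2 (S)-epichlorohydrin [(2S)-2-(chloromethyl)oxirane]
Product: 4 2,2-dimethyl-3-[(2S)-oxiran-2-yl]propanenitrile, via lithium chlorohydrin alkoxide 3 (not isolated)
Conditions: LiN(i-Pr)2 (1.05 equiv), THF, −78 °C; then 2 (1.5 equiv), −78 °C to rt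
Reagents that add atoms: none
Why: The α-cyano carbanion opens the epoxide at its unsubstituted carbon (SN2) and the alkoxide then closes onto the chloromethyl carbon (3-exo-tet), so the C–O bond at the stereocenter is never broken and the future C3 configuration is taken from the chiral pool (nitrile-anion alkylation with epichlorohydrin).

Step 2
Reactants: 4 2,2-dimethyl-3-[(2S)-oxiran-2-yl]propanenitrile
Product: 5 (4S)-4-hydroxy-2,2-dimethylhex-5-enenitrile
Conditions: Me3S+ I− (3 equiv), n-BuLi (2.9 equiv), THF, −10 °C to rt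
Reagents that add atoms: trimethylsulfonium iodide, C[S+](C)C.[I-]
Why: Dimethylsulfonium methylide opens the terminal epoxide at CH2 and excess ylide induces elimination of dimethyl sulfide from the resulting sulfonium, giving the one-carbon-homologated allylic alcohol (sulfonium-ylide epoxide-to-allylic-alcohol homologation) without touching the carbinol center.

Step 3
Reactants: 5 (4S)-4-hydroxy-2,2-dimethylhex-5-enenitrile
Product: 6 (4S)-4-{[tert-butyl(dimethyl)silyl]oxy}-2,2-dimethylhex-5-enenitrile
Conditions: TBSCl, imidazole, DMF, rt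
Reagents that add atoms: tert-butyldimethylsilyl chloride, CC(C)(C)[Si](C)(C)Cl
Why: Standard silylation of a secondary alcohol; the silyl ether masks the C3 oxygen through the organometallic steps.

Step 4
Reactants: 6 (4S)-4-{[tert-butyl(dimethyl)silyl]oxy}-2,2-dimethylhex-5-enenitrile
Product: 7 (4S)-4-{[tert-butyl(dimethyl)silyl]oxy}-2,2-dimethylhex-5-enal
Conditions: i-Bu2AlH (1.2 equiv), CH2Cl2, −78 °C; then aqueous Rochelle salt, rt
Reagents that add atoms: water, O
Why: i-Bu2AlH delivers a single hydride to the hindered tertiary nitrile and aqueous work-up hydrolyses the C=N bond to the non-enolisable aldehyde (nitrile half-reduction).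

Step 5
Reactants: 7 (4S)-4-{[tert-butyl(dimethyl)silyl]oxy}-2,2-dimethylhex-5-enal
Product: 8 tert-butyl{[(3S)-5,5-dimethylhept-1-en-6-yn-3-yl]oxy}dimethylsilane
Conditions: dimethyl (1-diazo-2-oxopropyl)phosphonate, K2CO3, MeOH, 0 °C to rt
Reagents that add atoms: dimethyl (1-diazo-2-oxopropyl)phosphonate (Ohira–Bestmann reagent), COP(=O)(OC)C(=[N+]=[N-])C(C)=O
Why: Seyferth–Gilbert homologation under Ohira–Bestmann conditions converts the α-quaternary aldehyde into the terminal alkyne through a vinylidene carbene 1,2-shift, with silyl ether and vinyl group as spectators.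

Step 6
Reactants: 8 tert-butyl{[(3S)-5,5-dimethylhept-1-en-6-yn-3-yl]oxy}dimethylsilane
Product: 9 ethyl (6S)-6-{[tert-butyl(dimethyl)silyl]oxy}-4,4-dimethyloct-7-en-2-ynoate
Conditions: n-BuLi, THF, −78 °C; then ClCO2Et, −78 to 0 °C
Reagents that add atoms: ethyl chloroformate, CCOC(Cl)=O
Why: Deprotonation of the terminal alkyne and C-acylation of the lithium acetylide with the chloroformate give the ynoate (acetylide carboxylation).

Step 7
Reactants: 9 ethyl (6S)-6-{[tert-butyl(dimethyl)silyl]oxy}-4,4-dimethyloct-7-en-2-ynoate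
Product: 10 ethyl (2Z)-3-[(4S)-4-{[tert-butyl(dimethyl)silyl]oxy}-2-methylhex-5-en-2-yl]-4-methylpenta-2,4-dienoate (ester cis to the quaternary carbon, isopropenyl cis to the vinylic hydrogen)
Conditions: CH2=C(Me)MgBr (2.2 equiv), CuBr·SMe2 (1.1 equiv), THF, −78 °C; then 9, −78 °C; MeOH quench at −78 °C
Reagents that add atoms: isopropenylmagnesium bromide, CC(=C)[Mg]Br
Why: Syn-carbocupration of the ynoate delivers the isopropenyl group to the β-carbon (C6) and copper to the α-carbon on the same side, and cold protonation with retention places hydrogen cis to isopropenyl and hence the ester cis to the quaternary C1, which is the C6=C7 geometry of the target; the low temperature prevents equilibration through the allenoate.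

Step 8
Reactants: 10 ethyl (2Z)-3-[(4S)-4-{[tert-butyl(dimethyl)silyl]oxy}-2-methylhex-5-en-2-yl]-4-methylpenta-2,4-dienoate
Product: 11 ethyl (2E)-2-[(4S)-4-{[tert-butyl(dimethyl)silyl]oxy}-2,6,6-trimethylcyclohex-2-en-1-ylidene]acetate
Conditions: second-generation Hoveyda–Grubbs catalyst RuCl2(H2IMes)(=CH-C6H4-2-O-i-Pr) (5 mol %), toluene (0.005 M), 80 °C, argon sparge
Reagents that add atoms: none
Why: The ruthenium alkylidene initiates at the monosubstituted C4 vinyl group, adds [2+2] to the 1,1-disubstituted methylene of the isopropenyl group and cycloreverts with loss of ethylene, so that the C4=C5 bond and ring A form in one event. The closest known reaction type is ring-closing metathesis of a 1,7-diene to a trisubstituted cyclohexene, here in its ene–diene variant that leaves a conjugated diene. The ring closes as a six-membered carbocycle between two terminal olefin carbons, helped by the gem-dimethyl group at C1 (Thorpe–Ingold effect). No stereocenter is created: the C3 silyl ether is a spectator and the C6=C7 geometry from step 7 is untouched, because the trisubstituted, ester-conjugated olefin is too electron-poor and hindered to engage the carbene and its participation would need a five-membered ring and an ester-substituted carbene. The selectivity needed is site selectivity among three olefins and ring closure over oligomerisation, secured by that electronic bias and by high dilution. The product carries the complete C4=C5–C6=C7 diene of ring A and, by later addition of the elements of water across the same C4=C5 bond, also serves ring B.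

Step 9
Reactants: 11 ethyl (2E)-2-[(4S)-4-{[tert-butyl(dimethyl)silyl]oxy}-2,6,6-trimethylcyclohex-2-en-1-ylidene]acetate
Product: 12 (2E)-2-[(4S)-4-{[tert-butyl(dimethyl)silyl]oxy}-2,6,6-trimethylcyclohex-2-en-1-ylidene]ethan-1-ol
Conditions: i-Bu2AlH (2.5 equiv), CH2Cl2, −78 °C
Reagents that add atoms: none
Why: i-Bu2AlH reduces the conjugated ester 1,2 to the allylic alcohol without touching the diene or the silyl ether.

Step 10
Reactants: 12 (2E)-2-[(4S)-4-{[tert-butyl(dimethyl)silyl]oxy}-2,6,6-trimethylcyclohex-2-en-1-ylidene]ethan-1-ol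
Product: 13 (2E)-2-[(4S)-4-{[tert-butyl(dimethyl)silyl]oxy}-2,6,6-trimethylcyclohex-2-en-1-ylidene]acetaldehyde
Conditions: MnO2 (activated, excess), CH2Cl2, rt
Reagents that add atoms: none
Why: MnO2 oxidises the primary allylic alcohol selectively to the dienal under neutral conditions that preserve the exocyclic geometry.

Step 11
Reactants: 13 (2E)-2-[(4S)-4-{[tert-butyl(dimethyl)silyl]oxy}-2,6,6-trimethylcyclohex-2-en-1-ylidene]acetaldehyde
Product: 14 (2E,4E)-4-[(4S)-4-{[tert-butyl(dimethyl)silyl]oxy}-2,6,6-trimethylcyclohex-2-en-1-ylidene]-2-methylbut-2-enal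
Conditions: Ph3P=C(Me)CHO (1.3 equiv), toluene, 80 °C
Reagents that add atoms: 2-(triphenylphosphoranylidene)propanal, CC(C=O)=P(c1ccccc1)(c1ccccc1)c1ccccc1
Why: Wittig olefination with the formyl-stabilised ylide is E-selective and stops after one homologation because the product trienal is less electrophilic; it installs C9 with its methyl group and C10 as the aldehyde.

Step 12
Reactants: 11 ethyl (2E)-2-[(4S)-4-{[tert-butyl(dimethyl)silyl]oxy}-2,6,6-trimethylcyclohex-2-en-1-ylidene]acetate
Product: 15 ethyl (2E)-2-[(4S)-4-hydroxy-2,6,6-trimethylcyclohex-2-en-1-ylidene]acetate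
Conditions: Bu4NF, AcOH (1:1), THF, 0 °C to rt
Reagents that add atoms: none
Why: Fluoride cleaves the silyl ether, and acetic acid buffering avoids base-induced isomerisation of the dienoate.

Step 13
Reactants: 15 ethyl (2E)-2-[(4S)-4-hydroxy-2,6,6-trimethylcyclohex-2-en-1-ylidene]acetate
Product: 16 ethyl (2E)-2-[(1R,5S,6S)-5-hydroxy-1,3,3-trimethyl-7-oxabicyclo[4.1.0]heptan-2-ylidene]acetate (epoxide oxygen cis to the hydroxyl)
Conditions: VO(acac)2 (3 mol %), t-BuOOH (1.5 equiv), CH2Cl2, 0 °C to rt
Reagents that add atoms: tert-butyl hydroperoxide, CC(C)(C)OO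
Why: In this hydroxyl-directed epoxidation the vanadate ester of the allylic C3 hydroxyl delivers oxygen to the adjacent C4=C5 bond on its own face, while the ester-conjugated C6=C7 bond is unreactive, so the oxygen-bearing C5 stereocenter is relayed from C3.

Step 14
Reactants: 16 ethyl (2E)-2-[(1R,5S,6S)-5-hydroxy-1,3,3-trimethyl-7-oxabicyclo[4.1.0]heptan-2-ylidene]acetate
Product: 17 ethyl (2E)-2-[(1R,5R,6S)-5-(benzoyloxy)-1,3,3-trimethyl-7-oxabicyclo[4.1.0]heptan-2-ylidene]acetate (benzoate trans to the epoxide oxygen)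
Conditions: PPh3, DIAD, PhCO2H, THF, 0 °C to rt
Reagents that add atoms: benzoic acid, OC(=O)c1ccccc1
Why: Mitsunobu esterification displaces the oxyphosphonium by SN2 with inversion at C3, putting the oxygen on the face opposite to the epoxide, which is the relative configuration of the ring B diol.

Step 15
Reactants: 17 ethyl (2E)-2-[(1R,5R,6S)-5-(benzoyloxy)-1,3,3-trimethyl-7-oxabicyclo[4.1.0]heptan-2-ylidene]acetate
Product: 19 (1S,3R,6E)-6-(2-hydroxyethylidene)-1,5,5-trimethylcyclohexane-1,3-diol, via anti-epoxy diol aluminate 18 (not isolated)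
Conditions: NaAlH2(OCH2CH2OMe)2 (Red-Al, 5 equiv), THF, 0 °C to rt; aqueous Rochelle salt
Reagents that add atoms: none
Why: The aluminium hydride reduces the ethyl ester to the primary allylic alcohol and cleaves the benzoate, and the C3 alkoxyaluminate, now trans to the epoxide, delivers hydride to C4 from the rear (SN2, as in Red-Al openings of 2,3-epoxy alcohols to 1,3-diols; C5 is fully substituted and cannot be attacked), so the C5–O bond is kept and the trans-3,5-diol with the tertiary alcohol results.

Step 16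
Reactants: 19 (1S,3R,6E)-6-(2-hydroxyethylidene)-1,5,5-trimethylcyclohexane-1,3-diol
Product: 20 (2E)-2-[(2S,4R)-2,4-dihydroxy-2,6,6-trimethylcyclohexylidene]acetaldehyde
Conditions: MnO2 (activated, excess), CH2Cl2, rt
Reagents that add atoms: none
Why: MnO2 oxidises only the primary allylic alcohol, leaving the saturated secondary and the tertiary alcohol untouched.

Step 17
Reactants: 20 (2E)-2-[(2S,4R)-2,4-dihydroxy-2,6,6-trimethylcyclohexylidene]acetaldehyde
Product: 21 (2E,4E)-4-[(2S,4R)-2,4-dihydroxy-2,6,6-trimethylcyclohexylidene]-2-methylbut-2-enal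
Conditions: Ph3P=C(Me)CHO (1.3 equiv), toluene, 80 °C
Reagents that add atoms: 2-(triphenylphosphoranylidene)propanal, CC(C=O)=P(c1ccccc1)(c1ccccc1)c1ccccc1
Why: E-selective Wittig olefination with the stabilised ylide tolerates the free hydroxyls and extends the enal by the C9'(Me)–C10' unit under neutral conditions that keep the 6'E geometry.

Step 18
Reactants: 22 (2E)-3-methylpent-2-en-4-yn-1-ol
Product: 23 (2E,4E)-3-methyl-5-(tributylstannyl)penta-2,4-dien-1-ol
Conditions: Bu3SnH (1.1 equiv), PdCl2(PPh3)2 (2 mol %), THF, 0 °C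
Reagents that add atoms: tributyltin hydride, CCCC[SnH](CCCC)CCCC
Why: Palladium-catalysed syn-hydrostannation of the terminal alkyne places tin on the terminal carbon and gives the (E)-alkenylstannane, while the (2E) olefin comes from the starting enynol.

Step 19
Reactants: 23 (2E,4E)-3-methyl-5-(tributylstannyl)penta-2,4-dien-1-ol
Product: 24 tributyl[(1E,3E)-5-bromo-3-methylpenta-1,3-dien-1-yl]stannane
Conditions: CBr4, PPh3, 2,6-lutidine, CH2Cl2, −20 °C
Reagents that add atoms: carbon tetrabromide, BrC(Br)(Br)Br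
Why: Appel bromination of the primary allylic alcohol under buffered conditions spares the acid-sensitive alkenylstannane.

Step 20
Reactants: 24 tributyl[(1E,3E)-5-bromo-3-methylpenta-1,3-dien-1-yl]stannane
Product: 25 diethyl [(2E,4E)-3-methyl-5-(tributylstannyl)penta-2,4-dien-1-yl]phosphonate
Conditions: P(OEt)3 (neat), 90 °C
Reagents that add atoms: triethyl phosphite, CCOP(OCC)OCC
Why: Michaelis–Arbuzov reaction of the primary allylic bromide gives the allylic phosphonate.

Step 21
Reactants: 25 diethyl [(2E,4E)-3-methyl-5-(tributylstannyl)penta-2,4-dien-1-yl]phosphonate (half of the batch)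
Product: 26 diethyl [(2E,4E)-5-iodo-3-methylpenta-2,4-dien-1-yl]phosphonate
Conditions: I2 (1.05 equiv), CH2Cl2, 0 °C, dark; aqueous Na2S2O3
Reagents that add atoms: iodine, II
Why: Iododestannylation replaces tin by iodine at the alkenyl carbon through electrophilic ipso substitution with retention of the (E) geometry; the allylic phosphonate is inert to iodine at this temperature.

Step 22
Reactants: 25 diethyl [(2E,4E)-3-methyl-5-(tributylstannyl)penta-2,4-dien-1-yl]phosphonate (the other half of the batch); 26 diethyl [(2E,4E)-5-iodo-3-methylpenta-2,4-dien-1-yl]phosphonate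
Product: 27 tetraethyl [(2E,4E,6E,8E)-3,8-dimethyldeca-2,4,6,8-tetraene-1,10-diyl]bis(phosphonate)
Conditions: Pd2(dba)3 (2.5 mol %), AsPh3 (20 mol %), NMP, rt, dark
Reagents that add atoms: none
Why: Stille cross-coupling (oxidative addition of the alkenyl iodide to zerovalent palladium, tin-to-palladium transmetalation, reductive elimination) forms the C15–C15' bond with retention of both olefin geometries, and because both partners come from 25 the C2 symmetry of the chain is exploited.

Step 23
Reactants: 14 (2E,4E)-4-[(4S)-4-{[tert-butyl(dimethyl)silyl]oxy}-2,6,6-trimethylcyclohex-2-en-1-ylidene]-2-methylbut-2-enal; 27 tetraethyl [(2E,4E,6E,8E)-3,8-dimethyldeca-2,4,6,8-tetraene-1,10-diyl]bis(phosphonate)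
Product: 28 diethyl [(2E,4E,6E,8E,10E,12E,14E)-14-[(4S)-4-{[tert-butyl(dimethyl)silyl]oxy}-2,6,6-trimethylcyclohex-2-en-1-ylidene]-3,8,12-trimethyltetradeca-2,4,6,8,10,12-hexaen-1-yl]phosphonate
Conditions: 27 (3 equiv), NaN(SiMe3)2 (1.1 equiv), THF, −78 °C; then 14 (1 equiv), −78 to 0 °C, dark
Reagents that add atoms: none
Why: Horner–Wadsworth–Emmons olefination of the non-enolisable trienal with the mono-anion of the bis-phosphonate, used in excess so that single olefination dominates, forms the C10=C11 bond E-selectively.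

Step 24
Reactants: 28 diethyl [(2E,4E,6E,8E,10E,12E,14E)-14-[(4S)-4-{[tert-butyl(dimethyl)silyl]oxy}-2,6,6-trimethylcyclohex-2-en-1-ylidene]-3,8,12-trimethyltetradeca-2,4,6,8,10,12-hexaen-1-yl]phosphonate; 21 (2E,4E)-4-[(2S,4R)-2,4-dihydroxy-2,6,6-trimethylcyclohexylidene]-2-methylbut-2-enal
Product: 29 (3S,3'R,5'S)-3-O-[tert-butyl(dimethyl)silyl] ether of the all-E target triol
Conditions: 28 (1.0 equiv), 21 (1.1 equiv), KOt-Bu (3.5 equiv), THF, −30 to 0 °C, dark
Reagents that add atoms: none
Why: The second Horner–Wadsworth–Emmons olefination forms C10'=C11' (E); the aldehyde is non-enolisable, its two hydroxyls are carried as potassium alkoxides, and the 6'E geometry is safe because the carbanion sits on the other fragment.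

Step 25
Reactants: 29 (3S,3'R,5'S)-3-O-[tert-butyl(dimethyl)silyl] ether of the all-E target triol
Product: 30 target CNP0269135.1, all-E retro-carotenoid triol with (3S) in ring A and (3'R,5'S) in ring B
Conditions: Bu4NF, AcOH (1:1), THF, rt, dark
Reagents that add atoms: none
Why: Buffered fluoride removes the last silyl ether from the allylic C3 oxygen without base-induced isomerisation of the polyene.

**Compound list**

1 | isobutyronitrile | CC(C)C#N | starting material
2 | (S)-epichlorohydrin | ClC[C@@H]1CO1 | starting material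
3 | lithium (2S)-1-chloro-4-cyano-4-methylpentan-2-olate (lithium chlorohydrin alkoxide) | ClC[C@@H]([O-])CC(C)(C)C#N.[Li+] | intermediate
4 | 2,2-dimethyl-3-[(2S)-oxiran-2-yl]propanenitrile | C1[C@@H](O1)CC(C)(C)C#N | intermediate
5 | (4S)-4-hydroxy-2,2-dimethylhex-5-enenitrile | C=C[C@@H](O)CC(C)(C)C#N | intermediate
6 | (4S)-4-{[tert-butyl(dimethyl)silyl]oxy}-2,2-dimethylhex-5-enenitrile | C=C[C@@H](O[Si](C)(C)C(C)(C)C)CC(C)(C)C#N | intermediate
7 | (4S)-4-{[tert-butyl(dimethyl)silyl]oxy}-2,2-dimethylhex-5-enal | C=C[C@@H](O[Si](C)(C)C(C)(C)C)CC(C)(C)C=O | intermediate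
8 | tert-butyl{[(3S)-5,5-dimethylhept-1-en-6-yn-3-yl]oxy}dimethylsilane | C=C[C@@H](O[Si](C)(C)C(C)(C)C)CC(C)(C)C#C | intermediate
9 | ethyl (6S)-6-{[tert-butyl(dimethyl)silyl]oxy}-4,4-dimethyloct-7-en-2-ynoate | C=C[C@@H](O[Si](C)(C)C(C)(C)C)CC(C)(C)C#CC(=O)OCC | intermediate
10 | ethyl (2Z)-3-[(4S)-4-{[tert-butyl(dimethyl)silyl]oxy}-2-methylhex-5-en-2-yl]-4-methylpenta-2,4-dienoate | C=C[C@@H](O[Si](C)(C)C(C)(C)C)CC(C)(C)\C(=C/C(=O)OCC)C(C)=C | intermediate
11 | ethyl (2E)-2-[(4S)-4-{[tert-butyl(dimethyl)silyl]oxy}-2,6,6-trimethylcyclohex-2-en-1-ylidene]acetate | CC1=C[C@@H](O[Si](C)(C)C(C)(C)C)CC(C)(C)\C1=C/C(=O)OCC | intermediate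
12 | (2E)-2-[(4S)-4-{[tert-butyl(dimethyl)silyl]oxy}-2,6,6-trimethylcyclohex-2-en-1-ylidene]ethan-1-ol | CC1=C[C@@H](O[Si](C)(C)C(C)(C)C)CC(C)(C)\C1=C/CO | intermediate
13 | (2E)-2-[(4S)-4-{[tert-butyl(dimethyl)silyl]oxy}-2,6,6-trimethylcyclohex-2-en-1-ylidene]acetaldehyde | CC1=C[C@@H](O[Si](C)(C)C(C)(C)C)CC(C)(C)\C1=C/C=O | intermediate
14 | (2E,4E)-4-[(4S)-4-{[tert-butyl(dimethyl)silyl]oxy}-2,6,6-trimethylcyclohex-2-en-1-ylidene]-2-methylbut-2-enal | CC1=C[C@@H](O[Si](C)(C)C(C)(C)C)CC(C)(C)\C1=C/C=C(C)/C=O | intermediate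
15 | ethyl (2E)-2-[(4S)-4-hydroxy-2,6,6-trimethylcyclohex-2-en-1-ylidene]acetate | CC1=C[C@@H](O)CC(C)(C)\C1=C/C(=O)OCC | intermediate
16 | ethyl (2E)-2-[(1R,5S,6S)-5-hydroxy-1,3,3-trimethyl-7-oxabicyclo[4.1.0]heptan-2-ylidene]acetate | CCOC(=O)/C=C1\C(C)(C)C[C@H](O)[C@H]2[C@]1(C)O2 | intermediate
17 | ethyl (2E)-2-[(1R,5R,6S)-5-(benzoyloxy)-1,3,3-trimethyl-7-oxabicyclo[4.1.0]heptan-2-ylidene]acetate | CCOC(=O)/C=C1\C(C)(C)C[C@@H](OC(=O)c3ccccc3)[C@H]2[C@]1(C)O2 | intermediate
18 | (2E)-2-[(1R,5R,6S)-5-hydroxy-1,3,3-trimethyl-7-oxabicyclo[4.1.0]heptan-2-ylidene]ethan-1-ol, present as its aluminium alkoxide (anti-epoxy diol aluminate) | OC/C=C1\C(C)(C)C[C@@H](O)[C@H]2[C@]1(C)O2 | intermediate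
19 | (1S,3R,6E)-6-(2-hydroxyethylidene)-1,5,5-trimethylcyclohexane-1,3-diol | OC/C=C1\C(C)(C)C[C@@H](O)C[C@]1(C)O | intermediate
20 | (2E)-2-[(2S,4R)-2,4-dihydroxy-2,6,6-trimethylcyclohexylidene]acetaldehyde | O=C/C=C1\C(C)(C)C[C@@H](O)C[C@]1(C)O | intermediate
21 | (2E,4E)-4-[(2S,4R)-2,4-dihydroxy-2,6,6-trimethylcyclohexylidene]-2-methylbut-2-enal | O=C/C(C)=C/C=C1\C(C)(C)C[C@@H](O)C[C@]1(C)O | intermediate
22 | (2E)-3-methylpent-2-en-4-yn-1-ol | C#C/C(C)=C/CO | starting material
23 | (2E,4E)-3-methyl-5-(tributylstannyl)penta-2,4-dien-1-ol | CCCC[Sn](CCCC)(CCCC)/C=C/C(C)=C/CO | intermediate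
24 | tributyl[(1E,3E)-5-bromo-3-methylpenta-1,3-dien-1-yl]stannane | CCCC[Sn](CCCC)(CCCC)/C=C/C(C)=C/CBr | intermediate
25 | diethyl [(2E,4E)-3-methyl-5-(tributylstannyl)penta-2,4-dien-1-yl]phosphonate | CCCC[Sn](CCCC)(CCCC)/C=C/C(C)=C/CP(=O)(OCC)OCC | intermediate
26 | diethyl [(2E,4E)-5-iodo-3-methylpenta-2,4-dien-1-yl]phosphonate | CCOP(=O)(OCC)C/C=C(C)/C=C/I | intermediate
27 | tetraethyl [(2E,4E,6E,8E)-3,8-dimethyldeca-2,4,6,8-tetraene-1,10-diyl]bis(phosphonate) | CCOP(=O)(OCC)C/C=C(C)/C=C/C=C/C(C)=C/CP(=O)(OCC)OCC | intermediate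
28 | diethyl [(2E,4E,6E,8E,10E,12E,14E)-14-[(4S)-4-{[tert-butyl(dimethyl)silyl]oxy}-2,6,6-trimethylcyclohex-2-en-1-ylidene]-3,8,12-trimethyltetradeca-2,4,6,8,10,12-hexaen-1-yl]phosphonate | CC1=C[C@@H](O[Si](C)(C)C(C)(C)C)CC(C)(C)\C1=C/C=C(C)/C=C/C=C(C)/C=C/C=C/C(C)=C/CP(=O)(OCC)OCC | intermediate
29 | (3S,3'R,5'S)-3-O-[tert-butyl(dimethyl)silyl] ether of the all-E target triol | CC1=C[C@@H](O[Si](C)(C)C(C)(C)C)CC(C)(C)\C1=C/C=C(C)/C=C/C=C(C)/C=C/C=C/C(C)=C/C=C/C(C)=C/C=C1\C(C)(C)C[C@@H](O)C[C@]1(C)O | intermediate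
30 | CNP0269135.1, all-E retro-carotenoid triol, (3S) in ring A and (3'R,5'S) in ring B | CC1=C[C@@H](O)CC(C)(C)\C1=C/C=C(C)/C=C/C=C(C)/C=C/C=C/C(C)=C/C=C/C(C)=C/C=C1\C(C)(C)C[C@@H](O)C[C@]1(C)O | target

**Count and risks**

Total step count: 25. Longest linear sequence: 16 steps (steps 1–8, 12–17, 24, 25).

Risk 1, step 8. The metathesis may stall or go astray: the carbene can be held up by the hindered cross-conjugated diene terminus, or intermolecular metathesis can outrun ring closure. The fallback closes the same C4=C5 bond on a simpler diene and installs the ylidene afterwards. It sets out from 6: copper-catalysed (CuBr) addition of isopropenylmagnesium bromide in refluxing THF and mild acidic hydrolysis of the ketimine should give (6S)-6-{[tert-butyl(dimethyl)silyl]oxy}-2,4,4-trimethylocta-1,7-dien-3-one F1. Ring-closing metathesis with the second-generation Grubbs catalyst should give (4S)-4-{[tert-butyl(dimethyl)silyl]oxy}-2,6,6-trimethylcyclohex-2-en-1-one F2. Lithium ethoxyacetylide should add to the hindered carbonyl to give (4S)-4-{[tert-butyl(dimethyl)silyl]oxy}-1-(ethoxyethynyl)-2,6,6-trimethylcyclohex-2-en-1-ol F3 (either epimer at the new carbinol). Meyer–Schuster rearrangement (Sc(OTf)3, EtOH/CH2Cl2) should then give 11 together with its (Z)-isomer, to be removed by chromatography or equilibrated with a trace of iodine. The route is rejoined at 11.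

Risk 2, step 15. Hydride delivery may be misdirected: conjugate (SN2') attack at C7 with transposition of the exocyclic olefin, or incomplete opening of the hindered epoxide. The fallback replaces the Mitsunobu/hydride pair by an oxidation-level detour and sets out from 16. Dess–Martin oxidation should give ethyl (2E)-2-[(1R,6R)-1,3,3-trimethyl-5-oxo-7-oxabicyclo[4.1.0]heptan-2-ylidene]acetate F4. SmI2 (THF/MeOH, −90 °C) should cleave the C–O bond α to the ketone, the normal course for α,β-epoxy ketones, to give ethyl (2E)-2-[(2S)-2-hydroxy-2,6,6-trimethyl-4-oxocyclohexylidene]acetate F5. Hydroxyl-directed anti reduction with Me4NBH(OAc)3 (Evans–Saksena reduction) should give ethyl (2E)-2-[(2S,4R)-2,4-dihydroxy-2,6,6-trimethylcyclohexylidene]acetate F6, and i-Bu2AlH should reduce its ester to rejoin the route at 19.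

Risk 3, step 23. The symmetrical bis-phosphonate may be olefinated twice, and the trisubstituted olefin next to the carbanion may lose its geometry. The fallback joins two differentiated C20 halves at the central C15–C15' bond by cross-coupling, and sets out from 14, 25, 26 and 21. Horner–Wadsworth–Emmons olefination of 14 with the anion of 25 should give tributyl{(1E,3E,5E,7E,9E)-9-[(4S)-4-{[tert-butyl(dimethyl)silyl]oxy}-2,6,6-trimethylcyclohex-2-en-1-ylidene]-3,7-dimethylnona-1,3,5,7-tetraen-1-yl}stannane F7. The same olefination of 21 with the anion of 26 (excess base to carry the two hydroxyls as alkoxides) should give (1S,3R,6E)-6-[(2E,4E,6E,8E)-9-iodo-3,7-dimethylnona-2,4,6,8-tetraen-1-ylidene]-1,5,5-trimethylcyclohexane-1,3-diol F8. Stille coupling of F7 with F8 (Pd2(dba)3, AsPh3, NMP, rt) should give 29, where the route is rejoined before the final desilylation.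

**Further compounds**

F1 | step 8 | (6S)-6-{[tert-butyl(dimethyl)silyl]oxy}-2,4,4-trimethylocta-1,7-dien-3-one | C=C[C@@H](O[Si](C)(C)C(C)(C)C)CC(C)(C)C(=O)C(C)=C
F2 | step 8 | (4S)-4-{[tert-butyl(dimethyl)silyl]oxy}-2,6,6-trimethylcyclohex-2-en-1-one | CC1=C[C@@H](O[Si](C)(C)C(C)(C)C)CC(C)(C)C1=O
F3 | step 8 | (4S)-4-{[tert-butyl(dimethyl)silyl]oxy}-1-(ethoxyethynyl)-2,6,6-trimethylcyclohex-2-en-1-ol | CCOC#CC1(O)C(C)=C[C@@H](O[Si](C)(C)C(C)(C)C)CC1(C)C
F4 | step 15 | ethyl (2E)-2-[(1R,6R)-1,3,3-trimethyl-5-oxo-7-oxabicyclo[4.1.0]heptan-2-ylidene]acetate | CCOC(=O)/C=C1\C(C)(C)CC(=O)[C@H]2[C@]1(C)O2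
F5 | step 15 | ethyl (2E)-2-[(2S)-2-hydroxy-2,6,6-trimethyl-4-oxocyclohexylidene]acetate | CCOC(=O)/C=C1\C(C)(C)CC(=O)C[C@]1(C)O
F6 | step 15 | ethyl (2E)-2-[(2S,4R)-2,4-dihydroxy-2,6,6-trimethylcyclohexylidene]acetate | CCOC(=O)/C=C1\C(C)(C)C[C@@H](O)C[C@]1(C)O
F7 | step 23 | tributyl{(1E,3E,5E,7E,9E)-9-[(4S)-4-{[tert-butyl(dimethyl)silyl]oxy}-2,6,6-trimethylcyclohex-2-en-1-ylidene]-3,7-dimethylnona-1,3,5,7-tetraen-1-yl}stannane | CC1=C[C@@H](O[Si](C)(C)C(C)(C)C)CC(C)(C)\C1=C/C=C(C)/C=C/C=C(C)/C=C/[Sn](CCCC)(CCCC)CCCC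
F8 | step 23 | (1S,3R,6E)-6-[(2E,4E,6E,8E)-9-iodo-3,7-dimethylnona-2,4,6,8-tetraen-1-ylidene]-1,5,5-trimethylcyclohexane-1,3-diol | I/C=C/C(C)=C/C=C/C(C)=C/C=C1\C(C)(C)C[C@@H](O)C[C@]1(C)O
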